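Do not wait for the target in Monday's run to reach the whole charge: it cannot, for it reads 85.3% at 2.50 h and 85.4% at 4.00 h, with starting material at 0%. Ask first, then, what the end state is.

| flask | solid substrate | free catalyst | remark | time |
|---|---|---|---|---|
| Thursday's | 0.050 M | 0.5 mol% | run made earlier |  |
| Monday's | 0.050 M | 0.75 mol% | run made earlier |  |
| Tuesday's | 0.075 M | 1 mol% | run made earlier |  |
| flask | 0.050 M | 1 mol% |  | 4.0 h |

| run | time / h | target / % | starting material / % |
|---|---|---|---|
| Thursday's | 1.00 | 42.9 | 23.9 |
| Thursday's | 2.00 | 76.5 | 4.4 |
| Thursday's | 3.00 | 78.5 | 0.5 |
| Thursday's | 4.00 | 80.5 | 0.2 |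
| Monday's | 0.500 | 27.5 | 20.6 |
| Monday's | 1.33 | 77.0 | 11.3 |
| Monday's | 2.50 | 85.3 | 0.7 |
| Monday's | 4.00 | 85.4 | 0 |
| Tuesday's | 0.500 | 28.9 | 10.7 |
| Tuesday's | 1.33 | 83.0 | 7.6 |
| Tuesday's | 2.50 | 88.5 | 0 |
| Tuesday's | 4.00 | 88.4 | 0.4 |

(scatter of a reading: 0.5 percentage points)

- solid substrate is a solid; its amount is given per volume of the solution
- the numbers in the tables scatter by 0.5 percentage points (one standard deviation)
- at the start none of the solid substrate is in solution
- starting material is what solid substrate becomes in solution
- starting material means what is dissolved; the solid is not counted in it

1. how much target there is at 4.0 h, in percent of the solid substrate charged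
2. concentration of starting material in solution at 4.0 h, in percent of saturation

Take each run's last target reading, divide what is missing by what was found, and multiply by that run's catalyst loading. Thursday's run gives 0.12 mol%, Monday's 0.13 mol% and Tuesday's 0.13 mol%, though Tuesday's loading is twice Thursday's and its charge is heavier. Keep their mean, 0.13 mol%, as the loss-loading product, a selectivity read in reverse.

Divide it by this flask's loading: the loss per target is 0.127, so expect 88.7% of target. Monday's run, at the same charge with less catalyst, reads 0% of starting material at 4.00 h, so expect saturation near zero in this flask.

The forecast, holding that “More catalyst improves selectivity”, gives 87.5%, slightly below my figure, and 0.3% of saturation.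

The flask gives 88.8% of target and 0% of saturation.

    starting material + free catalyst → catalyst intermediate A (k = 170 /M/min)
    catalyst intermediate A → catalyst intermediate B (k = 400 /min)
    catalyst intermediate B → free catalyst + target (k = 12.0 /min)
    solid substrate ⇌ starting material, rate k4*(cs4 - [starting material]) while solid is left; crystals form when [starting material] > cs4 (solubility = 16.0 mM, k = 0.110 /min)
    starting material + target → side product (k = 0.200 /M/min)

Move each setting of this flask alone by the same factor, up or down, and the target shifts at most thus: free catalyst (2.9 points), then solid substrate (0.057 points), then time (under 0.05 points). Now use the product once more: its loss per target of 0.127 stands beside the flask's side product per target, 0.126, at 4.00 h.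

For the neighbour flask at 1.7 mol%, the product gives a loss per target of 0.0746, hence 93.1% of target. That flask gives 93.2%.

The numbers in the tables stem from a simulated flask from invented constants; noise was put on by code.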